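**Retrosynthetic overview**

1. Numbering: ring A is C1(=O)–C2(CH3)=C3–C4(OH)–C5–C6, with the side chain C1′–C16′ on C5. The key cut is the C5′–C6′ bond (CH2–CH=), made by nickel-electrocatalytic decarboxylative alkenylation of a C12 N-hydroxyphthalimide ester (acyl carbon lost as CO2) with a C14 (E)-alkenyl iodide, two electrophiles joined at a cathode.
2. Enabling feature: C5′ is an unbranched primary sp3 carbon without a stereocentre, so it can be reached as a radical from a 4-methylhex-4-enoic acid terminus. C6′ is the CH end of the (E)-trisubstituted C6′=C7′(CH3) olefin, so it can be reached as a 2-methylalk-1-enyl iodide of fixed geometry. The C1 ketone of ring A is masked as a dioxolane (ring B) so that C2=C3 is no radical acceptor.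
3. Second cut: C5–C1′, by α′-alkylation of a ketal-protected 3-methylcyclohexenone with a Johnson–Claisen-derived (E)-allylic bromide. C4 and C5 are then set together by Noyori hydrogenation under dynamic kinetic resolution (C4 carbonyl to cis C4–OH).
4. Third cut: the alkenyl iodide comes from geranyl bromide by propargylation and carboalumination–iodination.
5. Rings: ring A is bought intact and only re-functionalised (C2 methyl by conjugate addition and Saegusa–Ito oxidation). Ring B is present from the start and is opened in the last step. No ring is formed in the route.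

Key step: step 11

Assumption: the sense of induction in step 7 is taken by analogy with 2-alkylcyclohexanones and cyclohexenones under the same ruthenium catalysts; should a trial run give the (8R,9R) series, the mirror-image catalyst would be used instead.

**Route**

Step 1
Reactants: 1 1,4-dioxaspiro[4.5]dec-6-en-8-one
Product: 2 trimethyl[(6-methyl-1,4-dioxaspiro[4.5]dec-7-en-8-yl)oxy]silane (racemic)
Conditions: MeMgBr, CuBr·SMe2 (5 mol%), TMSCl, DMPU, THF, −78 °C; Et3N, pentane work-up
Reagents that add atoms: methylmagnesium bromide C[Mg]Br; chlorotrimethylsilane C[Si](C)(C)Cl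
Why: Copper-catalysed conjugate addition of the Grignard reagent with in situ silylation should deliver the methyl group to C6, the only β-carbon, and fix the enolate as one regioisomeric silyl enol ether; the C6 stereocentre is racemic and is erased in step 2.

Step 2
Reactants: 2 trimethyl[(6-methyl-1,4-dioxaspiro[4.5]dec-7-en-8-yl)oxy]silane
Product: 3 6-methyl-1,4-dioxaspiro[4.5]dec-6-en-8-one
Conditions: Pd(OAc)2 (10 mol%), O2 (1 atm), DMSO, rt
Reagents that add atoms: none
Why: Aerobic Saegusa–Ito oxidation, in which the palladium enolate formed from 2 can undergo β-hydride elimination only toward C6, should restore the enone with the methyl group on the β-carbon and leaves no stereocentre.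

Step 3
Reactants: 4 [(tert-butyldimethylsilyl)oxy]acetaldehyde; 5 isopropenylmagnesium bromide
Product: 6 1-[(tert-butyldimethylsilyl)oxy]-3-methylbut-3-en-2-ol (racemic)
Conditions: THF, −78 → 0 °C; then H2O
Reagents that add atoms: none
Why: Grignard 1,2-addition to the aldehyde should give the secondary allylic alcohol; its carbinol centre is racemic and is destroyed in step 4.

Step 4
Reactants: 6 1-[(tert-butyldimethylsilyl)oxy]-3-methylbut-3-en-2-ol
Product: 7 ethyl (4E)-6-[(tert-butyldimethylsilyl)oxy]-4-methylhex-4-enoate
Conditions: MeC(OEt)3 (5 equiv), EtCO2H (cat.), 140 °C, EtOH distilled off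
Reagents that add atoms: triethyl orthoacetate CC(OCC)(OCC)OCC
Why: Johnson–Claisen rearrangement through a chair transition state with the CH2OTBS group equatorial should give the (E)-trisubstituted olefin and the two-carbon ester arm in one operation.

Step 5
Reactants: 7 ethyl (4E)-6-[(tert-butyldimethylsilyl)oxy]-4-methylhex-4-enoate
Product: 8 ethyl (4E)-6-bromo-4-methylhex-4-enoate
Conditions: PPh3, Br2 (Ph3PBr2 preformed), CH2Cl2, 0 °C → rt; pentane trituration, filtration
Reagents that add atoms: bromine BrBr
Why: Appel-type bromination, in which dibromotriphenylphosphorane converts the primary allylic silyl ether into an alkoxyphosphonium salt that bromide displaces by SN2 at the unhindered CH2, should give the bromide with the (E)-geometry kept.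

Step 6
Reactants: 3 6-methyl-1,4-dioxaspiro[4.5]dec-6-en-8-one; 8 ethyl (4E)-6-bromo-4-methylhex-4-enoate
Product: 10 ethyl (4E)-4-methyl-6-(6-methyl-8-oxo-1,4-dioxaspiro[4.5]dec-6-en-9-yl)hex-4-enoate (racemic), via lithium enolate 9 (not isolated)
Conditions: LDA (commercial solution), THF, −78 °C; then 8, DMPU, −78 → −30 °C
Reagents that add atoms: none
Why: Kinetic α′-deprotonation of the enone at C9 gives the cross-conjugated enolate, whose SN2 alkylation by the primary allylic bromide should proceed without allylic transposition; the new C9 stereocentre is racemic and base-labile, which step 7 exploits.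

Step 7
Reactants: 10 ethyl (4E)-4-methyl-6-(6-methyl-8-oxo-1,4-dioxaspiro[4.5]dec-6-en-9-yl)hex-4-enoate
Product: 12 (4E)-6-[(8S,9S)-8-hydroxy-6-methyl-1,4-dioxaspiro[4.5]dec-6-en-9-yl]-4-methylhex-4-enoic acid, via hydroxy ester 11 (not isolated)
Conditions: H2 (8 atm), trans-RuCl2[(S)-tolbinap][(R,R)-dpen] (1 mol%), KOtBu (0.3 equiv), i-PrOH, rt; then aq. KOH, 40 °C; then 1 M HCl to pH 5, 0 °C
Reagents that add atoms: potassium hydroxide [K+].[OH-]
Why: Noyori asymmetric hydrogenation under dynamic kinetic resolution, in which alkoxide racemises C9 through the enolate while the chiral ruthenium hydride reduces only the carbonyl of the (9S)-ketone from the face anti to the C9 side chain, should set C8 (S) by catalyst control and C9 (S) with the cis relationship by the coupled resolution, and hydroxide then saponifies the ester in the same pot so that any alkoxide exchange of the ester is of no consequence.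

Step 8
Reactants: 12 (4E)-6-[(8S,9S)-8-hydroxy-6-methyl-1,4-dioxaspiro[4.5]dec-6-en-9-yl]-4-methylhex-4-enoic acid
Product: 13 1,3-dioxoisoindolin-2-yl (4E)-6-[(8S,9S)-8-hydroxy-6-methyl-1,4-dioxaspiro[4.5]dec-6-en-9-yl]-4-methylhex-4-enoate
Conditions: N-hydroxyphthalimide, DIC, CH2Cl2, 0 °C → rt (no acyl-transfer catalyst)
Reagents that add atoms: N-hydroxyphthalimide ON1C(=O)c2ccccc2C1=O
Why: Carbodiimide esterification should activate only the carboxylic acid, because the hindered secondary alcohol is far less nucleophilic than the N-hydroxyimide, and gives the redox-active ester.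

Step 9
Reactants: 14 trimethyl(prop-1-yn-1-yl)silane; 15 geranyl bromide, (2E)-1-bromo-3,7-dimethylocta-2,6-diene
Product: 18 (5E)-6,10-dimethylundeca-5,9-dien-1-yne, via lithiated silylpropyne 16 (not isolated), via silyl enyne 17 (not isolated)
Conditions: n-BuLi, THF, −78 °C; then 15, −78 °C → rt; then K2CO3 (cat.), MeOH, rt
Reagents that add atoms: none
Why: Propargylic lithiation and SN2 alkylation with the allylic bromide (silicon blocks the alkyne terminus and disfavours the allenyl product), followed by methanolysis of the C–Si bond, should give the terminal alkyne with the (5E)-olefin untouched.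

Step 10
Reactants: 18 (5E)-6,10-dimethylundeca-5,9-dien-1-yne
Product: 20 (1E,5E)-1-iodo-2,6,10-trimethylundeca-1,5,9-triene, via alkenylalane 19 (not isolated)
Conditions: Me3Al, Cp2ZrCl2 (0.25 equiv), CH2Cl2, 0 °C → rt; then I2, THF, −30 → 0 °C
Reagents that add atoms: trimethylaluminium C[Al](C)C; iodine II
Why: Negishi zirconium-catalysed carboalumination adds methyl and aluminium syn across the terminal alkyne with aluminium at the terminus, and iodinolysis with retention should give the (E)-2-methylalkenyl iodide.

Step 11
Reactants: 13 1,3-dioxoisoindolin-2-yl (4E)-6-[(8S,9S)-8-hydroxy-6-methyl-1,4-dioxaspiro[4.5]dec-6-en-9-yl]-4-methylhex-4-enoate; 20 (1E,5E)-1-iodo-2,6,10-trimethylundeca-1,5,9-triene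
Product: 21 (8S,9S)-6-methyl-9-[(2E,6E,10E)-3,7,11,15-tetramethylhexadeca-2,6,10,14-tetraen-1-yl]-1,4-dioxaspiro[4.5]dec-6-en-8-ol
Conditions: NiCl2·6H2O (10 mol%), 2,2′-bipyridine (10 mol%), AgNO3 (0.3 equiv), LiCl, DMF, Mg anode, reticulated vitreous carbon cathode, undivided cell, constant current, rt
Reagents that add atoms: none
Why: Nickel-electrocatalytic decarboxylative alkenylation: cathodically generated low-valent nickel–bipyridine should add oxidatively into the C–I bond of 20 with retention, while single-electron reduction of the ester 13 releases phthalimide anion and CO2 and leaves a primary radical at C5′ (C2 of the hexenoate chain), which the alkenylnickel captures; reductive elimination from the resulting trivalent nickel forges the C5′–C6′ bond, and the magnesium anode supplies the two electrons. The closest known reaction type is the silver-nanoparticle-assisted nickel-electrocatalytic coupling of redox-active esters with (E)-2-methylalkenyl iodides used to assemble 1,5-polyene terpenoid chains. The step closes no ring and creates no stereocentre: C8 and C9 lie five or more bonds from the radical and are not touched, and the (E)-geometry of C6′=C7′ is inherited from 20 because oxidative addition and reductive elimination are stereoretentive. It needs cross-coupling over homo-coupling of two electrophiles, which the different activation modes (two-electron for the sp2 iodide, one-electron for the ester) should secure. It also needs the radical to survive until capture: its 3-exo closure onto C2′=C3′ is reversible and unproductive, the (E)-olefin holds the allylic C1′–H out of reach for 1,5-hydrogen transfer, and ring B keeps C2=C3 from acting as a conjugate acceptor. The free C8–OH and the three trisubstituted olefins should be spectators at the mild cathode potential.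

Step 12
Reactants: 21 (8S,9S)-6-methyl-9-[(2E,6E,10E)-3,7,11,15-tetramethylhexadeca-2,6,10,14-tetraen-1-yl]-1,4-dioxaspiro[4.5]dec-6-en-8-ol
Product: 22 (4S,5S)-4-hydroxy-2-methyl-5-[(2E,6E,10E)-3,7,11,15-tetramethylhexadeca-2,6,10,14-tetraen-1-yl]cyclohex-2-en-1-one
Conditions: PPTS (cat.), acetone/H2O (10:1), rt
Reagents that add atoms: water O
Why: Acid-catalysed ketal hydrolysis of the allylic dioxolane through the conjugated oxocarbenium ion should unveil the enone under conditions too mild to dehydrate the γ-hydroxy enone or protonate the trisubstituted olefins, and no stereocentre is touched.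

**Compound list**

1 | 1,4-dioxaspiro[4.5]dec-6-en-8-one | O=C1C=CC2(CC1)OCCO2 | starting material
2 | trimethyl[(6-methyl-1,4-dioxaspiro[4.5]dec-7-en-8-yl)oxy]silane (racemic) | CC1C=C(O[Si](C)(C)C)CCC12OCCO2 | intermediate
3 | 6-methyl-1,4-dioxaspiro[4.5]dec-6-en-8-one | CC1=CC(=O)CCC12OCCO2 | intermediate
4 | [(tert-butyldimethylsilyl)oxy]acetaldehyde | O=CCO[Si](C)(C)C(C)(C)C | starting material
5 | isopropenylmagnesium bromide | CC(=C)[Mg]Br | starting material
6 | 1-[(tert-butyldimethylsilyl)oxy]-3-methylbut-3-en-2-ol (racemic) | CC(=C)C(O)CO[Si](C)(C)C(C)(C)C | intermediate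
7 | ethyl (4E)-6-[(tert-butyldimethylsilyl)oxy]-4-methylhex-4-enoate | CCOC(=O)CC/C(C)=C/CO[Si](C)(C)C(C)(C)C | intermediate
8 | ethyl (4E)-6-bromo-4-methylhex-4-enoate | CCOC(=O)CC/C(C)=C/CBr | intermediate
9 | lithium 6-methyl-1,4-dioxaspiro[4.5]deca-6,8-dien-8-olate (not isolated) | [Li+].[O-]C1=CCC2(OCCO2)C(C)=C1 | intermediate
10 | ethyl (4E)-4-methyl-6-(6-methyl-8-oxo-1,4-dioxaspiro[4.5]dec-6-en-9-yl)hex-4-enoate (racemic) | CCOC(=O)CC/C(C)=C/CC1CC2(OCCO2)C(C)=CC1=O | intermediate
11 | ethyl (4E)-6-[(8S,9S)-8-hydroxy-6-methyl-1,4-dioxaspiro[4.5]dec-6-en-9-yl]-4-methylhex-4-enoate (not isolated) | CCOC(=O)CC/C(C)=C/C[C@H]1CC2(OCCO2)C(C)=C[C@H]1O | intermediate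
12 | (4E)-6-[(8S,9S)-8-hydroxy-6-methyl-1,4-dioxaspiro[4.5]dec-6-en-9-yl]-4-methylhex-4-enoic acid | OC(=O)CC/C(C)=C/C[C@H]1CC2(OCCO2)C(C)=C[C@H]1O | intermediate
13 | 1,3-dioxoisoindolin-2-yl (4E)-6-[(8S,9S)-8-hydroxy-6-methyl-1,4-dioxaspiro[4.5]dec-6-en-9-yl]-4-methylhex-4-enoate | O=C(CC/C(C)=C/C[C@H]1CC2(OCCO2)C(C)=C[C@H]1O)ON1C(=O)c2ccccc2C1=O | intermediate
14 | trimethyl(prop-1-yn-1-yl)silane | CC#C[Si](C)(C)C | starting material
15 | geranyl bromide, (2E)-1-bromo-3,7-dimethylocta-2,6-diene | CC(C)=CCC/C(C)=C/CBr | starting material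
16 | [3-(trimethylsilyl)prop-2-yn-1-yl]lithium (not isolated) | [Li]CC#C[Si](C)(C)C | intermediate
17 | [(5E)-6,10-dimethylundeca-5,9-dien-1-yn-1-yl]trimethylsilane (not isolated) | CC(C)=CCC/C(C)=C/CCC#C[Si](C)(C)C | intermediate
18 | (5E)-6,10-dimethylundeca-5,9-dien-1-yne | CC(C)=CCC/C(C)=C/CCC#C | intermediate
19 | dimethyl[(1E,5E)-2,6,10-trimethylundeca-1,5,9-trien-1-yl]alumane (not isolated) | CC(C)=CCC/C(C)=C/CC/C(C)=C/[Al](C)C | intermediate
20 | (1E,5E)-1-iodo-2,6,10-trimethylundeca-1,5,9-triene | CC(C)=CCC/C(C)=C/CC/C(C)=C/I | intermediate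
21 | (8S,9S)-6-methyl-9-[(2E,6E,10E)-3,7,11,15-tetramethylhexadeca-2,6,10,14-tetraen-1-yl]-1,4-dioxaspiro[4.5]dec-6-en-8-ol | CC(C)=CCC/C(C)=C/CC/C(C)=C/CC/C(C)=C/C[C@H]1CC2(OCCO2)C(C)=C[C@H]1O | intermediate
22 | (4S,5S)-4-hydroxy-2-methyl-5-[(2E,6E,10E)-3,7,11,15-tetramethylhexadeca-2,6,10,14-tetraen-1-yl]cyclohex-2-en-1-one | CC(C)=CCC/C(C)=C/CC/C(C)=C/CC/C(C)=C/C[C@H]1CC(=O)C(C)=C[C@H]1O | target

**Step count**

Total steps: 12. Longest linear sequence: 8 steps (steps 3, 4, 5, 6, 7, 8, 11, 12).

**Steps most likely to fail**

Step 11. What may go wrong: hydrodehalogenation of the alkenyl iodide, or reductive dimerisation or hydrogen-atom quenching of the primary radical outrunning its capture by nickel, or passivation of the cathode. The fallback replaces the radical cross-electrophile coupling by a two-electron boron route. It sets out from 13: copper-catalysed decarboxylative borylation (Cu(acac)2, B2pin2, LiOH·H2O, MgCl2, dioxane/DMF, rt) should give the primary pinacol boronate (8S,9S)-6-methyl-9-[(2E)-3-methyl-5-(4,4,5,5-tetramethyl-1,3,2-dioxaborolan-2-yl)pent-2-en-1-yl]-1,4-dioxaspiro[4.5]dec-6-en-8-ol F1. Suzuki–Miyaura coupling of this boronate with 20 (Pd(OAc)2, RuPhos, aq. KOH, toluene, 80 °C) then comes back to the route at 21.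

Step 7. What may go wrong: epimerisation at C9 slower than carbonyl reduction, which would erode both diastereo- and enantioselectivity, or base-induced self-condensation of the enone before it is reduced. The fallback gives up the dynamic resolution for a reagent-controlled reduction of the racemate with separation. It sets out from 10: Corey–Bakshi–Shibata reduction (2-methyl-CBS-oxazaborolidine, BH3·SMe2, THF, −40 °C; one catalyst antipode, chosen for the drawn C8 configuration) should give the (8S)-carbinol from both ketone enantiomers, that is 11 together with its diastereomer ethyl (4E)-6-[(8S,9R)-8-hydroxy-6-methyl-1,4-dioxaspiro[4.5]dec-6-en-9-yl]-4-methylhex-4-enoate F2, which is removed by chromatography. Saponification of 11 (LiOH, THF/H2O) comes back to the route at 12.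

Step 6. What may go wrong: proton exchange between product and enolate leading to double alkylation, or competing γ-deprotonation at the C6 methyl group. The fallback uses a metallated hydrazone in place of the ketone enolate. It sets out from 3: condensation with 1,1-dimethylhydrazine (AcOH cat., EtOH, reflux) should give 1,1-dimethyl-2-(6-methyl-1,4-dioxaspiro[4.5]dec-6-en-8-ylidene)hydrazine F3. Deprotonation (LDA, THF, −78 °C) and alkylation with 8 should give ethyl (4E)-6-[8-(2,2-dimethylhydrazinylidene)-6-methyl-1,4-dioxaspiro[4.5]dec-6-en-9-yl]-4-methylhex-4-enoate F4. Hydrolysis of this hydrazone with Cu(OAc)2 in THF/H2O comes back to the route at 10.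

**Further compounds**

F1 | step 11 | (8S,9S)-6-methyl-9-[(2E)-3-methyl-5-(4,4,5,5-tetramethyl-1,3,2-dioxaborolan-2-yl)pent-2-en-1-yl]-1,4-dioxaspiro[4.5]dec-6-en-8-ol | CC1(C)OB(CC/C(C)=C/C[C@H]2CC3(OCCO3)C(C)=C[C@H]2O)OC1(C)C
F2 | step 7 | ethyl (4E)-6-[(8S,9R)-8-hydroxy-6-methyl-1,4-dioxaspiro[4.5]dec-6-en-9-yl]-4-methylhex-4-enoate | CCOC(=O)CC/C(C)=C/C[C@@H]1CC2(OCCO2)C(C)=C[C@H]1O
F3 | step 6 | 1,1-dimethyl-2-(6-methyl-1,4-dioxaspiro[4.5]dec-6-en-8-ylidene)hydrazine | CN(C)N=C1C=C(C)C2(CC1)OCCO2
F4 | step 6 | ethyl (4E)-6-[8-(2,2-dimethylhydrazinylidene)-6-methyl-1,4-dioxaspiro[4.5]dec-6-en-9-yl]-4-methylhex-4-enoate | CCOC(=O)CC/C(C)=C/CC1CC2(OCCO2)C(C)=CC1=NN(C)C
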